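The runs were computed for an exercise; the scatter is artificial.

Add up the red run at its last reading, 25.0 min, and 17.5 % of the substrate charged is neither product nor intermediate B. What that leftover is in the amber flask is the quarrel here.

| flask | substrate | partner | remark | time |
|---|---|---|---|---|
| amber | 20 mM | 80 mM (fed, over 2.5 min) | the very flask that is asked about, followed so far; the fed solution adds 1.0 times the starting volume |  |
| red | 20 mM | 160 mM (fed, over 2.5 min) | run made earlier; the fed solution adds 1.0 times the starting volume |  |
| flask | 20 mM | 80.0 mM (fed, over 2.5 min) | the fed solution adds 1.0 times the starting volume | 1.0 h |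

| run | time / min | product / % | intermediate B / % |
|---|---|---|---|
| amber | 1.50 | 4.1 | 2.5 |
| amber | 5.00 | 17.8 | 17.6 |
| amber | 8.00 | 22.5 | 32.1 |
| amber | 12.0 | 25.4 | 40.9 |
| amber | 20.0 | 25.6 | 47.9 |
| amber | 25.0 | 26.6 | 51.3 |
| amber | 30.0 | 26.8 | 52.9 |
| red | 1.33 | 6.5 | 1.6 |
| red | 4.00 | 25.4 | 12.0 |
| red | 6.00 | 33.5 | 20.2 |
| red | 10.0 | 36.9 | 32.4 |
| red | 15.0 | 40.3 | 39.3 |
| red | 20.0 | 39.9 | 41.3 |
| red | 25.0 | 40.6 | 41.9 |

(readings scatter by 1 percentage point)

- which holds at 1.0 h: what has brought the reaction to rest, or that it has not come to rest (it is still moving / forward and back rates have come level / the partner has run out first / all of the substrate has reacted)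
- amount of product at 1.0 h, in percent of the substrate charged
- amount of intermediate B at 1.0 h, in percent of the substrate charged

- charges are per starting volume, the dose included; the dosed solution carries all of it
- the analysis behind the earlier runs scatters by 1 percentage point, standard deviation
- the reaction counts as stopped when no species that holds the substrate changes by six tenths of a point or more over the second half of the time

Both sides use one number, the end ratio: intermediate B over the leftover at the last reading of the red run, 2.39. The amber run, with half the partner, reads 2.61 at its last point, and a scatter of 1 percentage point per reading doesn't separate the two.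

The forecast takes the leftover for substrate: “This points to a reversible substrate ⇌ B equilibrium.” Its verdict at 1.0 h is "forward and back rates have come level", with 27.5 % product (26 % to 29.5 %) and 53.5 % intermediate B (51.5 % to 56 %).

I write the balance of substrate, the limiting reagent, and put the leftover to the test with partner. In the amber run, after the feed of 2.5 min, product gained 0.0285 min⁻¹ per unit of leftover between 5.00 min and 8.00 min, but 0.00288 min⁻¹ between 12.0 min and 30.0 min. Both are readings, the late one resting on a gain of 1.4 points with a scatter of 1 point per reading. Yet by 30.0 min product has used only 6.70 % of the partner, so c(partner) has barely moved since the feed ended. So I answer that the substrate has reacted away and the late leftover is another form, which partner doesn't touch. With product staying near 26.8 %, the end ratio leaves 51.6 % for intermediate B, less than the forecast's 53.5 %.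

The flask gives: all of the substrate has reacted, with 26.1 % product and 52.8 % intermediate B. At that time c(substrate) stands at 0 %, and the leftover is intermediate A, 21.1 %.

    substrate → intermediate A (k = 0.00290 s⁻¹)
    intermediate A ⇌ intermediate B (K = 2.50, k = 0.00280 s⁻¹)
    substrate + partner → product (k = 0.0330 M⁻¹ s⁻¹)

In the flask at 2.822 min, substrate was going to intermediate A 2.3 times as fast as to product. The product step's net turnover up to the asked time is 26.1 %, and the other 73.9 % stands as the two intermediates, of which the end ratio on 26.1 % product makes 52.1 % intermediate B. The forecast's reading of the leftover as substrate fits the flask at 2.5 min, when substrate, at 57.4 %, exceeded intermediate A, at 27.5 %.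

In the flask with 200 mM of partner, product reaches 45.1 %, so the end ratio leaves 38.7 % for intermediate B. The computed result is 39.2 %.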